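**Retrosynthetic overview**

- The strategy rests on ring B of the depsidone, a hexasubstituted benzene whose six carbons carry in sequence the lactone oxygen, the diaryl ether oxygen, a free hydroxyl, the pyranone oxygen, the ketone carbon and a methyl group.
- Late disconnections: ether and acetal cleavage; the pyranone C–O bond (oxa-Michael of the ring B phenol onto a 3-methylbut-2-enoyl group); the seven-membered lactone C–O bond.
- Key disconnection: the ring B bond between the lactone-oxygen carbon and the methyl-bearing carbon, made by thermal 4π opening and 6π closure of a 4-alkenyl-4-hydroxycyclobutenone.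
- That cyclobutenone comes from an alkenyllithium and an aryl isopropyl squarate. The crowded diaryl ether is made as a phenoxide addition–elimination on a squaric ester chloride, not as an arene–arene coupling.
- Order of rings: ring A is bought (orsellinic acid), ring B is built in step 12, the lactone ring in step 14, the pyranone in step 16.

Key step: step 12

Assumption: the target is achiral and the butenyl alkene geometry is erased on aromatisation, so racemic intermediates and diastereomer mixtures are carried without stereocontrol.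

**Step 1**
Reactants: 1 orsellinic acid
Product: 2 allyl 2,4-dihydroxy-6-methylbenzoate
Conditions: allyl bromide, KHCO3, DMF, rt
Reagents that add atoms: allyl bromide, C=CCBr
Why: Carboxylate alkylation (SN2) under bicarbonate, which ionises only the carboxylic acid, so the phenols stay free and the mild temperature avoids decarboxylation.

**Step 2**
Reactants: 2 allyl 2,4-dihydroxy-6-methylbenzoate
Product: 3 allyl 4-(benzyloxy)-2-hydroxy-6-methylbenzoate
Conditions: BnBr, K2CO3, acetone, reflux
Reagents that add atoms: benzyl bromide, BrCc1ccccc1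
Why: Williamson ether synthesis at the 4-hydroxyl only, because the 2-hydroxyl is hydrogen-bonded to the ester carbonyl and flanked by it.

**Step 3**
Reactants: 3 allyl 4-(benzyloxy)-2-hydroxy-6-methylbenzoate
Product: 4 allyl 4-(benzyloxy)-3-formyl-2-hydroxy-6-methylbenzoate
Conditions: MgCl2, Et3N, (CH2O)n, MeCN, reflux; then 1 M HCl
Reagents that add atoms: paraformaldehyde (formaldehyde), C=O
Why: Magnesium-mediated ortho-formylation of a phenol (Casnati–Skattebøl reaction) delivers formaldehyde only ortho to the phenoxide, and the single free ortho carbon is C3 between the hydroxyl and the benzyloxy group; a second formaldehyde oxidises the hydroxymethyl stage to the aldehyde.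

**Step 4**
Reactants: 4 allyl 4-(benzyloxy)-3-formyl-2-hydroxy-6-methylbenzoate
Product: 5 allyl 4-(benzyloxy)-3-(dimethoxymethyl)-2-hydroxy-6-methylbenzoate
Conditions: HC(OMe)3, MeOH, CSA (cat.), 40 °C; then Et3N
Reagents that add atoms: trimethyl orthoformate, COC(OC)OC; methanol, CO
Why: Acid-catalysed acetalisation driven by the orthoformate masks the aldehyde against the organolithium of step 11; base quench and immediate use guard the labile ortho-hydroxy acetal.

**Step 5**
Reactants: 6 diisopropyl squarate
Product: 7 sodium 2-isopropoxy-3,4-dioxocyclobut-1-en-1-olate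
Conditions: NaOH (1.0 equiv), THF–H2O, 0 °C → rt; evaporate, dry
Reagents that add atoms: sodium hydroxide, [Na+].[OH-]
Why: Addition–elimination of hydroxide at one vinylogous ester carbon gives the squarate monoanion, which is deactivated toward a second attack, so hydrolysis should stop at the monoester.

**Step 6**
Reactants: 7 sodium 2-isopropoxy-3,4-dioxocyclobut-1-en-1-olate
Product: 8 3-chloro-4-isopropoxycyclobut-3-ene-1,2-dione
Conditions: (COCl)2, DMF (cat.), CH2Cl2, 0 °C → rt
Reagents that add atoms: oxalyl chloride, O=C(Cl)C(Cl)=O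
Why: Vilsmeier-type conversion of the vinylogous carboxylate into the vinylogous acid chloride, the same transformation that turns squaric acid into its dichloride.

**Step 7**
Reactants: 5 allyl 4-(benzyloxy)-3-(dimethoxymethyl)-2-hydroxy-6-methylbenzoate; 8 3-chloro-4-isopropoxycyclobut-3-ene-1,2-dione
Product: 10 allyl 4-(benzyloxy)-3-(dimethoxymethyl)-2-[(2-isopropoxy-3,4-dioxocyclobut-1-en-1-yl)oxy]-6-methylbenzoate, via sodium phenoxide 9 (not isolated)
Conditions: NaH, THF, 0 °C; then 8, −78 → 0 °C; non-aqueous work-up
Reagents that add atoms: none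
Why: Addition–elimination of the phenoxide at the chlorine-bearing sp2 carbon of the squaric ester chloride (an acylation-like substitution) forms the hindered aryl–oxygen bond, chloride leaving far more readily than isopropoxide.

**Step 8**
Reactants: 11 crotonaldehyde
Product: 13 (Z)-2-bromobut-2-enal, via dibromobutanal 12 (not isolated)
Conditions: Br2, CH2Cl2, 0 °C; then Et3N, 0 °C → rt
Reagents that add atoms: bromine, BrBr
Why: Anti addition of bromine followed by base-induced loss of HBr through the acidic α-proton (E1cB) should give the thermodynamically preferred bromoenal with methyl trans to formyl and cis to bromine.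

**Step 9**
Reactants: 13 (Z)-2-bromobut-2-enal; 14 2-methyl-1-propenylmagnesium bromide
Product: 15 (Z)-3-bromo-6-methylhepta-2,5-dien-4-ol (racemic)
Conditions: THF, −78 °C; then sat. aq. NH4Cl
Reagents that add atoms: none
Why: 1,2-Addition of the alkenyl Grignard reagent to the aldehyde at low temperature; the carbinol centre forms racemic and is oxidised away in step 16.

**Step 10**
Reactants: 15 (Z)-3-bromo-6-methylhepta-2,5-dien-4-ol
Product: 16 tert-butyl{[(Z)-3-bromo-6-methylhepta-2,5-dien-4-yl]oxy}dimethylsilane (racemic)
Conditions: TBSCl, imidazole, DMF, rt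
Reagents that add atoms: tert-butyldimethylsilyl chloride, CC(C)(C)[Si](C)(C)Cl
Why: Imidazole-promoted silylation of the secondary allylic alcohol gives an ether that withstands the organolithium and the thermolysis.

**Step 11**
Reactants: 16 tert-butyl{[(Z)-3-bromo-6-methylhepta-2,5-dien-4-yl]oxy}dimethylsilane; 10 aryl isopropyl squarate
Product: 18 allyl 4-(benzyloxy)-3-(dimethoxymethyl)-2-({3-hydroxy-2-isopropoxy-4-oxo-3-[(2Z)-4-(tert-butyldimethylsilyloxy)-6-methylhepta-2,5-dien-3-yl]cyclobut-1-en-1-yl}oxy)-6-methylbenzoate (mixture of diastereomers), via alkenyllithium 17 (not isolated)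
Conditions: t-BuLi (2.0 equiv), Et2O, −78 °C; then 10, THF, −78 °C; then sat. aq. NH4Cl at −78 °C
Reagents that add atoms: none
Why: Bromine–lithium exchange with retention of alkene geometry, then 1,2-addition of the alkenyllithium to a squarate carbonyl at −78 °C; the carbonyl next to the isopropoxy-bearing carbon should be attacked because its only vinylogous donor is the weakly donating aryloxy oxygen and it lies away from the bulky 2,6-disubstituted aryl group, while the hindered benzoate and the acetal are inert at this temperature; the carbinol centre forms without control and the diastereomers converge in step 12.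

**Step 12**
Reactants: 18 4-alkenyl-4-hydroxy-3-isopropoxy-2-aryloxycyclobutenone
Product: 21 allyl 4-(benzyloxy)-3-(dimethoxymethyl)-2-{2,5-dihydroxy-6-isopropoxy-3-methyl-4-[1-(tert-butyldimethylsilyloxy)-3-methylbut-2-en-1-yl]phenoxy}-6-methylbenzoate (racemic), via dienylketene 19 (not isolated), via cyclohexadienone 20 (not isolated)
Conditions: degassed toluene (0.02 M), 110 °C, Ar
Reagents that add atoms: none
Why: Heating opens the cyclobutenone by conrotatory 4π electrocyclic ring opening in which the hydroxyl on the carbinol carbon turns outward and the alkenyl group inward, so dienylketene 19 has its ketene carbon beside the CH(CH3) terminus. Thermal disrotatory 6π electrocyclisation then joins the ketene carbon, the future lactone-oxygen carbon, to that terminus and closes ring B as cyclohexa-2,4-dienone 20, and a proton shift from the ring CH to oxygen aromatises it; the closest known reaction type is the thermal ring expansion of squarate-derived 4-alkenyl-4-hydroxycyclobutenones to hydroquinones (Moore rearrangement). Ring B is therefore closed in a six-electron electrocyclic mode, and its four oxygens arrive one on each former squarate carbon in the fixed order hydroxyl, aryloxy, isopropoxy, hydroxyl. No stereocentre is created for keeps: the CH(CH3) centre of 20 vanishes on aromatisation, the silyloxy carbon is untouched, and both diastereomers of 18 should give the same racemic 21. The selectivity needed is outward rotation of the hydroxyl (torquoselectivity, secured by its lone-pair donor character) together with ring closure outpacing capture of the ketene; because the methyl group sits on the inner face of the closing terminus, a dilute, degassed, nucleophile-free solution is used and p-xylene at 138 °C is kept in reserve.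

**Step 13**
Reactants: 21 ring B hydroquinone allyl ester
Product: 23 4-(benzyloxy)-3-(dimethoxymethyl)-2-{2,5-dihydroxy-6-isopropoxy-3-methyl-4-[1-(tert-butyldimethylsilyloxy)-3-methylbut-2-en-1-yl]phenoxy}-6-methylbenzoic acid, via phenylsilyl ester 22 (not isolated)
Conditions: Pd(PPh3)4 (5 mol%), PhSiH3, CH2Cl2, rt, Ar; then H2O
Reagents that add atoms: none
Why: Palladium-catalysed deallylation (Tsuji–Trost type): zerovalent palladium ionises the allyl ester and hydride from the silane turns the allyl unit into propene under neutral, reducing conditions that keep the hydroquinone from oxidising, and water frees the acid from its silyl ester.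

**Step 14**
Reactants: 23 hydroquinone acid
Product: 24 3-(benzyloxy)-4-(dimethoxymethyl)-7-hydroxy-6-isopropoxy-1,9-dimethyl-8-[1-(tert-butyldimethylsilyloxy)-3-methylbut-2-en-1-yl]-11H-dibenzo[b,e][1,4]dioxepin-11-one
Conditions: EDC·HCl, DMAP (cat.), degassed CH2Cl2 (0.002 M), rt, Ar
Reagents that add atoms: none
Why: Carbodiimide lactonisation (Steglich conditions) at high dilution; only the hydroxyl ortho to the diaryl ether oxygen can reach the activated carboxyl and close the seven-membered lactone, whereas the para hydroxyl would need an impossible bridged ring.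

**Step 15**
Reactants: 24 silyl-protected depsidone
Product: 25 3-(benzyloxy)-4-(dimethoxymethyl)-7-hydroxy-8-(1-hydroxy-3-methylbut-2-en-1-yl)-6-isopropoxy-1,9-dimethyl-11H-dibenzo[b,e][1,4]dioxepin-11-one
Conditions: TBAF, AcOH (1:1), THF, 0 °C → rt
Reagents that add atoms: none
Why: Fluoride-mediated desilylation buffered with acetic acid, so that the aryl lactone is not opened and the ortho-hydroxybenzylic alcohol is not ionised.

**Step 16**
Reactants: 25 depsidone allylic alcohol
Product: 27 O-benzyl O-isopropyl dimethyl acetal of the target (2,2-dimethylchroman-4-one closed on ring B), via aryl enone 26 (not isolated)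
Conditions: MnO2 (excess), CH2Cl2, rt; filter; then DBU (cat.), CH2Cl2, rt
Reagents that add atoms: none
Why: MnO2 oxidises the allylic and benzylic alcohol selectively to the aryl enone, and base-catalysed intramolecular oxa-Michael addition (6-endo-trig) of the ortho phenol to the β,β-dimethyl enone closes the 2,2-dimethylchroman-4-one; the silyloxy stereocentre disappears.

**Step 17**
Reactants: 27 protected depsidone chromanone
Product: 28 target CNP0271978.0
Conditions: BCl3, pentamethylbenzene, CH2Cl2, −78 → 0 °C; then H2O
Reagents that add atoms: water, O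
Why: Lewis-acid ether cleavage: BCl3 removes the isopropyl and benzyl ethers (the cations are taken up by chloride and by pentamethylbenzene) and ionises the dimethyl acetal, which hydrolyses to the aldehyde on work-up, while the aryl lactone, the diaryl ether and the chromanone should stay intact.

**Compound list**

1 | orsellinic acid (2,4-dihydroxy-6-methylbenzoic acid) | Cc1cc(O)cc(O)c1C(=O)O | starting material
2 | allyl 2,4-dihydroxy-6-methylbenzoate | Cc1cc(O)cc(O)c1C(=O)OCC=C | intermediate
3 | allyl 4-(benzyloxy)-2-hydroxy-6-methylbenzoate | Cc1cc(OCc2ccccc2)cc(O)c1C(=O)OCC=C | intermediate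
4 | allyl 4-(benzyloxy)-3-formyl-2-hydroxy-6-methylbenzoate | Cc1cc(OCc2ccccc2)c(C=O)c(O)c1C(=O)OCC=C | intermediate
5 | allyl 4-(benzyloxy)-3-(dimethoxymethyl)-2-hydroxy-6-methylbenzoate | Cc1cc(OCc2ccccc2)c(C(OC)OC)c(O)c1C(=O)OCC=C | intermediate
6 | diisopropyl squarate (3,4-diisopropoxycyclobut-3-ene-1,2-dione) | CC(C)OC1=C(OC(C)C)C(=O)C1=O | starting material
7 | sodium 2-isopropoxy-3,4-dioxocyclobut-1-en-1-olate | CC(C)OC1=C([O-])C(=O)C1=O.[Na+] | intermediate
8 | 3-chloro-4-isopropoxycyclobut-3-ene-1,2-dione | CC(C)OC1=C(Cl)C(=O)C1=O | intermediate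
9 | sodium phenoxide of 5 (not isolated) | Cc1cc(OCc2ccccc2)c(C(OC)OC)c([O-])c1C(=O)OCC=C.[Na+] | intermediate
10 | allyl 4-(benzyloxy)-3-(dimethoxymethyl)-2-[(2-isopropoxy-3,4-dioxocyclobut-1-en-1-yl)oxy]-6-methylbenzoate (aryl isopropyl squarate) | CC(C)OC1=C(Oc2c(C(OC)OC)c(OCc3ccccc3)cc(C)c2C(=O)OCC=C)C(=O)C1=O | intermediate
11 | crotonaldehyde, (E)-but-2-enal | C/C=C/C=O | starting material
12 | (2R*,3S*)-2,3-dibromobutanal, racemic, one enantiomer drawn (not isolated) | C[C@H](Br)[C@H](Br)C=O | intermediate
13 | (Z)-2-bromobut-2-enal | C/C=C(\Br)C=O | intermediate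
14 | 2-methyl-1-propenylmagnesium bromide | CC(C)=C[Mg]Br | starting material
15 | (Z)-3-bromo-6-methylhepta-2,5-dien-4-ol, racemic | C/C=C(\Br)C(O)C=C(C)C | intermediate
16 | tert-butyl{[(Z)-3-bromo-6-methylhepta-2,5-dien-4-yl]oxy}dimethylsilane, racemic | C/C=C(\Br)C(O[Si](C)(C)C(C)(C)C)C=C(C)C | intermediate
17 | [4-(tert-butyldimethylsilyloxy)-6-methylhepta-2,5-dien-3-yl]lithium, lithium cis to the C1 methyl (not isolated) | C/C=C(\[Li])C(O[Si](C)(C)C(C)(C)C)C=C(C)C | intermediate
18 | 4-alkenyl-4-hydroxy-3-isopropoxy-2-aryloxycyclobutenone carrying ring A (full name in step 11), mixture of diastereomers | C/C=C(/C(O[Si](C)(C)C(C)(C)C)C=C(C)C)C1(O)C(OC(C)C)=C(Oc2c(C(OC)OC)c(OCc3ccccc3)cc(C)c2C(=O)OCC=C)C1=O | intermediate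
19 | dienylketene from ring opening of 18, hydroxyl outward (not isolated) | O=C=C(Oc1c(C(OC)OC)c(OCc2ccccc2)cc(C)c1C(=O)OCC=C)/C(OC(C)C)=C(/O)\C(=C/C)C(O[Si](C)(C)C(C)(C)C)C=C(C)C | intermediate
20 | 6-methylcyclohexa-2,4-dienone from 6π closure of 19, mixture of diastereomers (not isolated) | CC1C(=O)C(Oc2c(C(OC)OC)c(OCc3ccccc3)cc(C)c2C(=O)OCC=C)=C(OC(C)C)C(O)=C1C(O[Si](C)(C)C(C)(C)C)C=C(C)C | intermediate
21 | diaryl ether hydroquinone with all six ring B substituents (full name in step 12), racemic | Cc1c(O)c(Oc2c(C(OC)OC)c(OCc3ccccc3)cc(C)c2C(=O)OCC=C)c(OC(C)C)c(O)c1C(O[Si](C)(C)C(C)(C)C)C=C(C)C | intermediate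
22 | phenylsilyl ester of acid 23 (not isolated) | Cc1c(O)c(Oc2c(C(OC)OC)c(OCc3ccccc3)cc(C)c2C(=O)O[SiH2]c2ccccc2)c(OC(C)C)c(O)c1C(O[Si](C)(C)C(C)(C)C)C=C(C)C | intermediate
23 | hydroquinone benzoic acid (full name in step 13), racemic | Cc1c(O)c(Oc2c(C(OC)OC)c(OCc3ccccc3)cc(C)c2C(=O)O)c(OC(C)C)c(O)c1C(O[Si](C)(C)C(C)(C)C)C=C(C)C | intermediate
24 | 3-(benzyloxy)-4-(dimethoxymethyl)-7-hydroxy-6-isopropoxy-1,9-dimethyl-8-[1-(tert-butyldimethylsilyloxy)-3-methylbut-2-en-1-yl]-11H-dibenzo[b,e][1,4]dioxepin-11-one, racemic | Cc1cc(OCc3ccccc3)c(C(OC)OC)c2c1C(=O)Oc1c(C)c(C(O[Si](C)(C)C(C)(C)C)C=C(C)C)c(O)c(OC(C)C)c1O2 | intermediate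
25 | 3-(benzyloxy)-4-(dimethoxymethyl)-7-hydroxy-8-(1-hydroxy-3-methylbut-2-en-1-yl)-6-isopropoxy-1,9-dimethyl-11H-dibenzo[b,e][1,4]dioxepin-11-one, racemic | Cc1cc(OCc3ccccc3)c(C(OC)OC)c2c1C(=O)Oc1c(C)c(C(O)C=C(C)C)c(O)c(OC(C)C)c1O2 | intermediate
26 | 3-(benzyloxy)-4-(dimethoxymethyl)-7-hydroxy-6-isopropoxy-1,9-dimethyl-8-(3-methylbut-2-enoyl)-11H-dibenzo[b,e][1,4]dioxepin-11-one (not isolated) | Cc1cc(OCc3ccccc3)c(C(OC)OC)c2c1C(=O)Oc1c(C)c(C(=O)C=C(C)C)c(O)c(OC(C)C)c1O2 | intermediate
27 | protected target: ring A 3-O-benzyl and 4-dimethyl acetal, ring B 6-O-isopropyl, 2,2-dimethylpyran-4-one fused at C7 (oxygen) and C8 (ketone carbon) | Cc1cc(OCc4ccccc4)c(C(OC)OC)c2c1C(=O)Oc1c(C)c3c(c(OC(C)C)c1O2)OC(C)(C)CC3=O | intermediate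
28 | CNP0271978.0: depsidone with ring A 1-methyl, 3-hydroxy, 4-formyl and ring B 6-hydroxy, 9-methyl and a fused 2,2-dimethyl-2,3-dihydropyran-4-one | Cc1cc(O)c(C=O)c2c1C(=O)Oc1c(C)c3c(c(O)c1O2)OC(C)(C)CC3=O | target

**Step count**

Total steps: 17. Longest linear sequence: 12 steps (orsellinic acid 1 to target 28 through steps 1–4, 7 and 11–17).

**Steps most likely to fail**

Step 11. Alkenyllithium 17 carries its silyloxy group on the carbon next to the carbanion. Migration of silicon from oxygen to carbon, or loss of silanolate to an allene, may therefore consume the reagent before it adds to 10. The fallback sets out from alcohol 15 and squarate 10 and returns at 18. Alcohol 15 is deprotonated with MeLi and then exchanged with t-BuLi (Et2O, −78 °C) to the O,C-dilithio reagent lithium 3-lithio-6-methylhepta-2,5-dien-4-olate F1, which has no silyl group to migrate and an oxide that does not leave. Addition to 10 at −78 °C and NH4Cl quench should give the cyclobutenone diol F2. TBSCl with imidazole should then silylate only the secondary allylic hydroxyl and so deliver 18.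

Step 12. The methyl group lies on the inner side of the closing terminus, so the 6π closure may be slowed. The ketene may then be captured by the free hydroxyl after inward rotation (furanone formation) or the material may decay on prolonged heating. The fallback sets out from 18 and returns at 21. The tertiary hydroxyl is silylated (TMSCl, imidazole, DMF) to the trimethylsilyl ether F3. This known silyloxy variant of the ring expansion offers no hydroxyl to intercept the ketene and tolerates p-xylene at 138 °C, giving the mono-silylated hydroquinone F4. K2CO3 in MeOH at 0 °C under argon should remove the aryl trimethylsilyl group only and return 21.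

Step 14. Hydroquinone acid 23 may be oxidised to the quinone by traces of air under the basic coupling conditions. Activation of the doubly ortho-substituted acid may also end in N-acylurea or intermolecular acylation instead of seven-ring closure. The fallback reverses the order of the two ring closures; it sets out from 21 and returns at 27.
- TBAF/AcOH should give the hydroquinone allylic alcohol F5.
- MnO2 should oxidise both the hydroquinone and the allylic alcohol to the fully substituted acylquinone F6.
- Na2S2O4 (EtOAc–H2O) should reduce the quinone to the hydroquinone enone F7, which is not isolated; it closes by oxa-Michael addition (catalytic Et3N, argon) to the chromanone phenol allyl ester F8.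
- Deallylation (Pd(PPh3)4, PhSiH3) should give the chromanone phenol acid F9. Its one remaining phenol is no longer part of a free hydroquinone.
- Carbodiimide lactonisation (EDC·HCl, DMAP) of F9 should then lead to 27.

**Further compounds**

F1 | step 11 | lithium 3-lithio-6-methylhepta-2,5-dien-4-olate, lithium cis to the C1 methyl | C/C=C(\[Li])C(O[Li])C=C(C)C
F2 | step 11 | cyclobutenone diol, the desilyl analogue of 18 | C/C=C(/C(O)C=C(C)C)C1(O)C(OC(C)C)=C(Oc2c(C(OC)OC)c(OCc3ccccc3)cc(C)c2C(=O)OCC=C)C1=O
F3 | step 12 | tertiary trimethylsilyl ether of 18 | C/C=C(/C(O[Si](C)(C)C(C)(C)C)C=C(C)C)C1(O[Si](C)(C)C)C(OC(C)C)=C(Oc2c(C(OC)OC)c(OCc3ccccc3)cc(C)c2C(=O)OCC=C)C1=O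
F4 | step 12 | mono-trimethylsilyl ether of 21 (silyl on the hydroxyl next to the side chain) | Cc1c(O)c(Oc2c(C(OC)OC)c(OCc3ccccc3)cc(C)c2C(=O)OCC=C)c(OC(C)C)c(O[Si](C)(C)C)c1C(O[Si](C)(C)C(C)(C)C)C=C(C)C
F5 | step 14 | hydroquinone allylic alcohol, the desilyl analogue of 21 | Cc1c(O)c(Oc2c(C(OC)OC)c(OCc3ccccc3)cc(C)c2C(=O)OCC=C)c(OC(C)C)c(O)c1C(O)C=C(C)C
F6 | step 14 | acylquinone: 2-aryloxy-3-isopropoxy-5-(3-methylbut-2-enoyl)-6-methyl-1,4-benzoquinone carrying ring A | CC1=C(C(=O)C=C(C)C)C(=O)C(OC(C)C)=C(Oc2c(C(OC)OC)c(OCc3ccccc3)cc(C)c2C(=O)OCC=C)C1=O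
F7 | step 14 | hydroquinone enone | Cc1c(O)c(Oc2c(C(OC)OC)c(OCc3ccccc3)cc(C)c2C(=O)OCC=C)c(OC(C)C)c(O)c1C(=O)C=C(C)C
F8 | step 14 | chromanone phenol allyl ester | Cc1c(O)c(Oc3c(C(OC)OC)c(OCc4ccccc4)cc(C)c3C(=O)OCC=C)c(OC(C)C)c2OC(C)(C)CC(=O)c12
F9 | step 14 | chromanone phenol acid | Cc1c(O)c(Oc3c(C(OC)OC)c(OCc4ccccc4)cc(C)c3C(=O)O)c(OC(C)C)c2OC(C)(C)CC(=O)c12
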